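The vessel holds a racemate, a single-handed catalyst and a protic impurity while partner is fed in steadily, so each flask poses two questions: how much has turned over, and how was that turnover split between the mirror images?

all flasks: free catalyst 1.7 mM
- Monday's: left-handed substrate 0.17 M; right-handed substrate 0.17 M; partner 0.187 M (fed, over 5.0 d); protic impurity 0.024 M; run made earlier
- Sunday's: left-handed substrate 0.17 M; right-handed substrate 0.17 M; partner 0.187 M (fed, over 5.0 d); protic impurity 0.037 M; run made earlier
- Saturday's: left-handed substrate 0.26 M; right-handed substrate 0.26 M; partner 0.187 M (fed, over 5.0 d); protic impurity 0.017 M; run made earlier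
- alpha: left-handed substrate 0.17 M; right-handed substrate 0.17 M; partner 0.187 M (fed, over 5.0 d); protic impurity 0.0170 M; time 10 d
- eta: left-handed substrate 0.17 M; right-handed substrate 0.17 M; partner 0.187 M (fed, over 20 d); protic impurity 0.0170 M; time 10 d

- Monday's (time / d: right-handed substrate / %, left-handed substrate / %): 0.625: 50.3, 49.9; 1.04: 49.3, 49.5; 1.67: 48.2, 48.6; 2.50: 46.3, 44.1; 3.00: 47.5, 42.9; 5.00: 45.0, 34.9; 8.00: 42.3, 25.5
- Sunday's (time / d: right-handed substrate / %, left-handed substrate / %): 1.25: 49.5, 49.0; 2.50: 47.5, 43.3; 3.00: 46.0, 43.5; 5.00: 47.1, 35.8; 6.00: 46.2, 32.6; 8.00: 42.3, 28.0
- Saturday's (time / d: right-handed substrate / %, left-handed substrate / %): 0.625: 49.5, 49.5; 1.25: 49.5, 48.8; 2.50: 49.0, 44.6; 4.00: 48.2, 43.0; 8.00: 42.6, 30.4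

(scatter of a reading: 1 percentage point)

- free catalyst is single-handed; left-handed substrate and right-handed substrate are mirror images of each other, charged as a racemate, each of them at the stated concentration
- percentages count the whole charge, also what has not yet gone in
- an excess is below zero if the other one leads

* which one finishes higher in excess of right-handed substrate over left-handed substrate among what is left of the two ("neither" within 2 percentage points) (alpha / eta / neither)
* excess of right-handed substrate over left-handed substrate among what is left of the two at the end, alpha
* excess of right-handed substrate over left-handed substrate among what is left of the two at the end, eta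

At any moment the left-handed substrate is lost faster than the right-handed by the selectivity factor times the ratio of their amounts. From the logarithms of what was left of each in the last readings of the three runs, I read that factor as 3.54. Holding the split of the start, the excess is the converted share over the unconverted share, times the excess gain, which is the factor less one divided by the factor plus one: 0.559. As the left-handed substrate falls, the split drifts towards the right-handed, so this overstates the excess for a given conversion.

By 10 d eta had received 0.0935 M of partner. With none lost to the impurity, that is a top conversion of 27.5%, and so a ceiling of 21.2%. Monday's run had received the same amount by 2.50 d, with more impurity and less time, and its readings there showed 9.60% converted. Taking the split at its end value, 3.14 to one, for the whole loss gave an estimated floor of 5.49%.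

For alpha, with none lost to the impurity, the partner charge allows a conversion of 55.0%, which gives a ceiling of 68.4%. The excess read from Monday's run at 8.00 d, 24.8%, with more impurity and less time, served as the floor. That floor stood higher than eta's ceiling, so I expected alpha to finish higher.

The forecast said alpha, with 30% (24% to 36%) for alpha and 15% (10% to 19%) for eta, which it called “partner-starved”. Both central values lay between my bounds.

The flasks gave alpha, with 29.8% for alpha and 8.66% for eta, both between the bounds.

    partner + catalyst intermediate B → free catalyst + right-handed product (k = 4.40 × 10⁻⁴ M⁻¹ s⁻¹)
    free catalyst + left-handed substrate ⇌ catalyst intermediate A (K = 7.20 M⁻¹, k = 0.570 M⁻¹ s⁻¹)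
    partner + protic impurity → quenched reagent (k = 1.50 × 10⁻⁴ M⁻¹ s⁻¹)
    partner + catalyst intermediate A → free catalyst + left-handed product (k = 0.0380 M⁻¹ s⁻¹)
    free catalyst → spent catalyst (k = 9.80 × 10⁻⁶ s⁻¹)
    free catalyst + right-handed substrate ⇌ catalyst intermediate B (K = 150 M⁻¹, k = 0.200 M⁻¹ s⁻¹)
    free catalyst ⇌ dormant form (K = 0.510, k = 3.40 × 10⁻⁵ s⁻¹)

Eta had lost 13.7% of its substrates at 10.0 d, against the forecast's 22 percent, with 17.4% of its partner charge still free and 8.01% of its impurity unquenched. The excess gain on that conversion gave 8.87%. I then read the same alpha flask earlier, at 6.0 d, where 30.2% of left-handed and 43.9% of right-handed substrate stood. Its converted share was 26.0%, the excess gain gave 19.6%, and that flask stood at 18.5%.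

The runs come from a simulation for an exercise; the scatter is artificial.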